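**Plan**
- Numbering: tetralin C1 (carbinol), C2, C3, C4 (diarylmethine); ring A is the methoxy-bearing benzo ring, ring B the saturated ring. C2 and C3 are the only ring B atoms with neither a substituent nor a stereocentre, so the first cut is C2–C3 (made as C2=C3 by ring-closing metathesis). This opens ring B to a diene with one vinyl group on C1 and one on C4.
- Second cut: C4–C4a, a copper-catalysed SN2' arylation of a 3-(naphthalen-2-yl)allyl phosphate by a ring A arylboronate. Third cut: C1–C2, vinyl addition to 2-bromo-3-methoxybenzaldehyde. The naphthalene side chain comes from ortho-formylation of 8-methoxy-1-naphthol and a two-carbon olefination.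
- Forward: the ring A fragment (steps 1–3) and the naphthalene fragment (steps 4–8) are joined at C4 (step 9). Ring B then closes (step 10), C2=C3 is saturated (step 11) and both silicon-based protecting groups leave together (step 12).
- Stereochemistry: C1 (S) comes from a ligand-controlled vinylzinc addition, C4 (R) from a chiral carbene–copper catalyst. The trans-1,4 relation is therefore fixed before ring B exists, and the ring closure creates no stereocentre.

Key step: step 10

Assumption: the sense of induction in steps 1 and 9 is taken from the parent benzaldehyde and cinnamyl cases. Imidazolinium salt Q is 1-(2,6-diisopropylphenyl)-4,5-diphenyl-3-(2-sulfonatophenyl)-4,5-dihydroimidazolium (zwitterion), used as whichever antipode, (4S,5S) or (4R,5R), gives the 4R product; the remote C1 centre is not expected to override either catalyst.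

**Route**

Step 1
Reactants: 1 2-bromo-3-methoxybenzaldehyde
Product: 2 (S)-1-(2-bromo-3-methoxyphenyl)prop-2-en-1-ol
Conditions: Zn(CH=CH2)2 (1.5 equiv), (−)-3-exo-(dimethylamino)isoborneol (5 mol%), toluene–Et2O, 0 °C; aq. NH4Cl
Reagents that add atoms: divinylzinc, C=C[Zn]C=C
Why: Amino-alcohol-catalysed asymmetric organozinc addition to an aldehyde, in which the chiral zinc aminoalkoxide binds both partners and passes a vinyl group to the Si face of the carbonyl, setting C1 as S while the ortho bromine stays inert.

Step 2
Reactants: 2 (S)-1-(2-bromo-3-methoxyphenyl)prop-2-en-1-ol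
Product: 3 tert-butyl{[(S)-1-(2-bromo-3-methoxyphenyl)prop-2-en-1-yl]oxy}dimethylsilane
Conditions: TBSCl, imidazole, DMF, rt
Reagents that add atoms: tert-butyldimethylsilyl chloride, CC(C)(C)[Si](C)(C)Cl
Why: Standard silylation of a secondary alcohol, which removes the acidic proton before the organolithium step and later guards the benzylic allylic carbinol against ionisation and alkene migration without touching C1.

Step 3
Reactants: 3 tert-butyl{[(S)-1-(2-bromo-3-methoxyphenyl)prop-2-en-1-yl]oxy}dimethylsilane
Product: 6 2-{2-[(S)-1-(tert-butyldimethylsilyloxy)prop-2-en-1-yl]-6-methoxyphenyl}-5,5-dimethyl-1,3,2-dioxaborinane, via aryllithium 4 (not isolated), via arylboronic acid 5 (not isolated)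
Conditions: n-BuLi, THF, −78 °C; B(OMe)3, −78 °C to rt; aq. NH4Cl; neopentyl glycol, MgSO4, CH2Cl2, rt
Reagents that add atoms: trimethyl borate, COB(OC)OC; 2,2-dimethylpropane-1,3-diol, OCC(C)(C)CO
Why: Bromine–lithium exchange at −78 °C outruns deprotonation and oxygen-to-carbon silyl migration, the aryllithium is trapped at boron, and condensation with the diol gives the neopentyl glycol ester, the boronate type that hands aryl groups most readily to copper alkoxides.

Step 4
Reactants: 7 8-methoxy-1-naphthol
Product: 8 1-hydroxy-8-methoxy-2-naphthaldehyde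
Conditions: MgCl2, Et3N, (CH2O)n, MeCN, reflux; 1 M HCl
Reagents that add atoms: paraformaldehyde (as formaldehyde), C=O
Why: Casnati–Skattebøl ortho-formylation, in which the magnesium naphthoxide delivers formaldehyde to C2, the only free position ortho to the oxygen, and a second formaldehyde oxidises the hydroxymethyl intermediate to the aldehyde by hydride transfer.

Step 5
Reactants: 8 1-hydroxy-8-methoxy-2-naphthaldehyde
Product: 9 8-methoxy-1-{[2-(trimethylsilyl)ethoxy]methoxy}-2-naphthaldehyde
Conditions: NaH, DMF, 0 °C; SEMCl, 0 °C to rt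
Reagents that add atoms: 2-(trimethylsilyl)ethoxymethyl chloride, C[Si](C)(C)CCOCCl
Why: Williamson-type O-alkylation of the sodium naphthoxide by a reactive chloromethyl ether, giving a small acetal-type protecting group that tolerates base, hydride, alkoxide and ruthenium and is removed by fluoride at the end.

Step 6
Reactants: 9 8-methoxy-1-{[2-(trimethylsilyl)ethoxy]methoxy}-2-naphthaldehyde; 10 triethyl phosphonoacetate
Product: 11 ethyl (E)-3-(8-methoxy-1-{[2-(trimethylsilyl)ethoxy]methoxy}naphthalen-2-yl)prop-2-enoate
Conditions: NaH, THF, 0 °C to rt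
Reagents that add atoms: none
Why: Horner–Wadsworth–Emmons olefination of an aromatic aldehyde by a stabilised phosphonate anion, which is reliably E-selective.

Step 7
Reactants: 11 ethyl (E)-3-(8-methoxy-1-{[2-(trimethylsilyl)ethoxy]methoxy}naphthalen-2-yl)prop-2-enoate
Product: 12 (E)-3-(8-methoxy-1-{[2-(trimethylsilyl)ethoxy]methoxy}naphthalen-2-yl)prop-2-en-1-ol
Conditions: i-Bu2AlH (2.5 equiv), CH2Cl2, −78 °C to 0 °C; aq. potassium sodium tartrate
Reagents that add atoms: none
Why: 1,2-Reduction of an α,β-unsaturated ester by an aluminium hydride at low temperature gives the allylic alcohol and leaves the alkene geometry and the acetal untouched.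

Step 8
Reactants: 12 (E)-3-(8-methoxy-1-{[2-(trimethylsilyl)ethoxy]methoxy}naphthalen-2-yl)prop-2-en-1-ol
Product: 13 diethyl (E)-3-(8-methoxy-1-{[2-(trimethylsilyl)ethoxy]methoxy}naphthalen-2-yl)prop-2-en-1-yl phosphate
Conditions: ClP(O)(OEt)2, Et3N, DMAP (cat.), CH2Cl2, 0 °C; used without delay
Reagents that add atoms: diethyl chlorophosphate, CCOP(=O)(Cl)OCC
Why: O-Phosphorylation of a primary allylic alcohol installs the leaving group that copper-catalysed allylic substitution uses best, and the cold, basic conditions avoid ionisation of the electron-rich cinnamyl system.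

Step 9
Reactants: 6 2-{2-[(S)-1-(tert-butyldimethylsilyloxy)prop-2-en-1-yl]-6-methoxyphenyl}-5,5-dimethyl-1,3,2-dioxaborinane; 13 diethyl (E)-3-(8-methoxy-1-{[2-(trimethylsilyl)ethoxy]methoxy}naphthalen-2-yl)prop-2-en-1-yl phosphate
Product: 14 tert-butyl{[(S)-1-(3-methoxy-2-{(R)-1-(8-methoxy-1-{[2-(trimethylsilyl)ethoxy]methoxy}naphthalen-2-yl)prop-2-en-1-yl}phenyl)prop-2-en-1-yl]oxy}dimethylsilane
Conditions: CuCl (5 mol%), imidazolinium salt Q (5.5 mol%), NaOMe (1.5 equiv), THF, 30 °C
Reagents that add atoms: none
Why: Copper-catalysed enantioselective allylic substitution, in which the methoxide-activated boronate passes its aryl group to the carbene-bound copper alkoxide and the arylcopper attacks the γ-carbon of the phosphate anti to the leaving group (SN2'), the sulfonate-bearing carbene choosing the alkene face so that C4 forms as R and the terminal vinyl group appears, with C1 untouched.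

Step 10
Reactants: 14 tert-butyl{[(S)-1-(3-methoxy-2-{(R)-1-(8-methoxy-1-{[2-(trimethylsilyl)ethoxy]methoxy}naphthalen-2-yl)prop-2-en-1-yl}phenyl)prop-2-en-1-yl]oxy}dimethylsilane
Product: 15 tert-butyl{[(1S,4R)-5-methoxy-4-(8-methoxy-1-{[2-(trimethylsilyl)ethoxy]methoxy}naphthalen-2-yl)-1,4-dihydronaphthalen-1-yl]oxy}dimethylsilane
Conditions: second-generation Grubbs catalyst RuCl2(=CHPh)(PCy3)(H2IMes) (5 mol%), CH2Cl2 (0.005 M), 40 °C, argon; filtration through Et3N-washed silica
Reagents that add atoms: none
Why: The ruthenium benzylidene exchanges onto one terminal vinyl group, the new alkylidene adds across the other vinyl group in a [2+2] cycloaddition, and cycloreversion of the ruthenacyclobutane forms C2=C3 and expels ethene, whose escape drives the reaction. The closest known reaction type is ring-closing metathesis of ortho-bis(allyl)benzenes to 1,4-dihydronaphthalenes. Ring B closes as a six-membered carbocycle by joining the two vinyl carbons that become C2 and C3, the ortho placement of the two arms on ring A holding them close enough that cyclisation beats cross-metathesis at high dilution. No stereocentre is formed, and C1 and C4 keep their configurations because neither allylic C–H bond is broken in the metathesis cycle. The step needs chemoselectivity for metathesis over ruthenium hydride-induced alkene migration and over 1,4-elimination to a naphthalene; the silyl ether at C1, the protected naphthol, neutral conditions and a short reaction time are chosen to secure this.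

Step 11
Reactants: 15 tert-butyl{[(1S,4R)-5-methoxy-4-(8-methoxy-1-{[2-(trimethylsilyl)ethoxy]methoxy}naphthalen-2-yl)-1,4-dihydronaphthalen-1-yl]oxy}dimethylsilane
Product: 16 tert-butyl{[(1S,4R)-5-methoxy-4-(8-methoxy-1-{[2-(trimethylsilyl)ethoxy]methoxy}naphthalen-2-yl)-1,2,3,4-tetrahydronaphthalen-1-yl]oxy}dimethylsilane
Conditions: 2-nitrobenzenesulfonohydrazide (excess, in portions), Et3N, CH2Cl2, rt
Reagents that add atoms: none
Why: Diimide reduction, in which diazene released from the sulfonohydrazide by base transfers two hydrogens to C2=C3 in a concerted syn fashion, so no metal hydride is present that could move the double bond toward C1 or C4 or cleave a benzylic C–O bond, and both stereocentres are kept.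

Step 12
Reactants: 16 tert-butyl{[(1S,4R)-5-methoxy-4-(8-methoxy-1-{[2-(trimethylsilyl)ethoxy]methoxy}naphthalen-2-yl)-1,2,3,4-tetrahydronaphthalen-1-yl]oxy}dimethylsilane
Product: 17 (1S,4R)-4-(1-hydroxy-8-methoxynaphthalen-2-yl)-5-methoxy-1,2,3,4-tetrahydronaphthalen-1-ol
Conditions: Bu4NF (6 equiv), THF–DMPU, 60 °C, argon; aq. NH4Cl
Reagents that add atoms: none
Why: Fluoride-induced desilylation cleaves the silyl ether at C1 directly and fragments the SEM group to fluorotrimethylsilane, ethene and formaldehyde with release of the naphthoxide, and since no acid meets the benzylic carbinol, C1 cannot ionise and the trans relation is kept.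

**Compound list**
1 | 2-bromo-3-methoxybenzaldehyde | COc1cccc(C=O)c1Br | starting material
2 | (S)-1-(2-bromo-3-methoxyphenyl)prop-2-en-1-ol | COc1cccc([C@@H](O)C=C)c1Br | intermediate
3 | tert-butyl{[(S)-1-(2-bromo-3-methoxyphenyl)prop-2-en-1-yl]oxy}dimethylsilane | COc1cccc([C@@H](O[Si](C)(C)C(C)(C)C)C=C)c1Br | intermediate
4 | {2-[(S)-1-(tert-butyldimethylsilyloxy)prop-2-en-1-yl]-6-methoxyphenyl}lithium | COc1cccc([C@@H](O[Si](C)(C)C(C)(C)C)C=C)c1[Li] | intermediate
5 | {2-[(S)-1-(tert-butyldimethylsilyloxy)prop-2-en-1-yl]-6-methoxyphenyl}boronic acid | COc1cccc([C@@H](O[Si](C)(C)C(C)(C)C)C=C)c1B(O)O | intermediate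
6 | 2-{2-[(S)-1-(tert-butyldimethylsilyloxy)prop-2-en-1-yl]-6-methoxyphenyl}-5,5-dimethyl-1,3,2-dioxaborinane | COc1cccc([C@@H](O[Si](C)(C)C(C)(C)C)C=C)c1B1OCC(C)(C)CO1 | intermediate
7 | 8-methoxy-1-naphthol | COc1cccc2cccc(O)c12 | starting material
8 | 1-hydroxy-8-methoxy-2-naphthaldehyde | COc1cccc2ccc(C=O)c(O)c12 | intermediate
9 | 8-methoxy-1-{[2-(trimethylsilyl)ethoxy]methoxy}-2-naphthaldehyde | COc1cccc2ccc(C=O)c(OCOCC[Si](C)(C)C)c12 | intermediate
10 | triethyl phosphonoacetate | CCOC(=O)CP(=O)(OCC)OCC | starting material
11 | ethyl (E)-3-(8-methoxy-1-{[2-(trimethylsilyl)ethoxy]methoxy}naphthalen-2-yl)prop-2-enoate | CCOC(=O)/C=C/c1ccc2cccc(OC)c2c1OCOCC[Si](C)(C)C | intermediate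
12 | (E)-3-(8-methoxy-1-{[2-(trimethylsilyl)ethoxy]methoxy}naphthalen-2-yl)prop-2-en-1-ol | OC/C=C/c1ccc2cccc(OC)c2c1OCOCC[Si](C)(C)C | intermediate
13 | diethyl (E)-3-(8-methoxy-1-{[2-(trimethylsilyl)ethoxy]methoxy}naphthalen-2-yl)prop-2-en-1-yl phosphate | CCOP(=O)(OCC)OC/C=C/c1ccc2cccc(OC)c2c1OCOCC[Si](C)(C)C | intermediate
14 | tert-butyl{[(S)-1-(3-methoxy-2-{(R)-1-(8-methoxy-1-{[2-(trimethylsilyl)ethoxy]methoxy}naphthalen-2-yl)prop-2-en-1-yl}phenyl)prop-2-en-1-yl]oxy}dimethylsilane (the diene with vinyl groups on C1 and C4) | COc1cccc([C@@H](O[Si](C)(C)C(C)(C)C)C=C)c1[C@H](C=C)c1ccc2cccc(OC)c2c1OCOCC[Si](C)(C)C | intermediate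
15 | tert-butyl{[(1S,4R)-5-methoxy-4-(8-methoxy-1-{[2-(trimethylsilyl)ethoxy]methoxy}naphthalen-2-yl)-1,4-dihydronaphthalen-1-yl]oxy}dimethylsilane (trans) | COc1cccc2c1[C@@H](c1ccc3cccc(OC)c3c1OCOCC[Si](C)(C)C)C=C[C@@H]2O[Si](C)(C)C(C)(C)C | intermediate
16 | tert-butyl{[(1S,4R)-5-methoxy-4-(8-methoxy-1-{[2-(trimethylsilyl)ethoxy]methoxy}naphthalen-2-yl)-1,2,3,4-tetrahydronaphthalen-1-yl]oxy}dimethylsilane | COc1cccc2c1[C@@H](c1ccc3cccc(OC)c3c1OCOCC[Si](C)(C)C)CC[C@@H]2O[Si](C)(C)C(C)(C)C | intermediate
17 | (1S,4R)-4-(1-hydroxy-8-methoxynaphthalen-2-yl)-5-methoxy-1,2,3,4-tetrahydronaphthalen-1-ol | COc1cccc2c1[C@@H](c1ccc3cccc(OC)c3c1O)CC[C@@H]2O | target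

**Count**
Total: 12 steps. Longest linear sequence: 9 steps (7 to 17, steps 4–12); the ring A branch (1 to 17) is 7 steps.

**Steps most likely to fail**

Step 9. The aryl group on boron has two ortho substituents and may transfer to copper too slowly, so that protodeboronation takes over. The copper may also attack the α-carbon, or the wrong face of the congested γ-carbon, and erode regio- and enantiocontrol. The fallback sets C4 by stoichiometric chirality transfer and sets out from aldehyde 9 and bromide 3.
- Wittig olefination of 9 with Ph3P=CHC(O)CH3 in toluene should give (E)-4-(8-methoxy-1-{[2-(trimethylsilyl)ethoxy]methoxy}naphthalen-2-yl)but-3-en-2-one F1.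
- Corey–Bakshi–Shibata reduction with the (R)-configured B-methyl oxazaborolidine and BH3·SMe2 should give the (S,E)-configured but-3-en-2-ol F2.
- Esterification with pyridine-2-carboxylic acid (DCC, DMAP) should give the (S,E)-but-3-en-2-yl pyridine-2-carboxylate F3.
- Aryllithium 4, made from 3 as in step 3, is converted with MgBr2·OEt2 into {2-[(S)-1-(tert-butyldimethylsilyloxy)prop-2-en-1-yl]-6-methoxyphenyl}magnesium bromide F4.
- F4 with CuBr·SMe2 (half an equivalent relative to magnesium) in THF at 0 °C should displace the chelating picolinate of F3 in anti-SN2' fashion. Arylcopper reagents with two ortho substituents are competent in this reaction class. Attack anti to the leaving group through the conformer with the carbinol hydrogen eclipsing the alkene transfers the S configuration into the (R)-diarylmethine and gives the (E)-prop-1-enyl analogue of the diene, F5.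
- Ring-closing metathesis of F5 under the conditions of step 10 expels propene in place of ethene and comes back to the route at 15.

Step 1. An uncatalysed or magnesium-salt-promoted racemic addition may compete with the ligand-accelerated pathway and lower the enantiomeric purity at C1, which would show up as a diastereomer after step 9. The fallback sets out from 1.
- Addition of CH2=CHMgBr in THF at −78 °C should give racemic 1-(2-bromo-3-methoxyphenyl)prop-2-en-1-ol F6.
- Sharpless kinetic resolution (Ti(OiPr)4, L-(+)-diisopropyl tartrate, t-BuOOH 0.6 equiv, 4 Å molecular sieves, CH2Cl2, −20 °C) should epoxidise the (R)-enantiomer to (S)-(2-bromo-3-methoxyphenyl)[(R)-oxiran-2-yl]methanol F7.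
- The unreacted (S)-alcohol is 2, where the fallback rejoins the route.

Step 11. Diazene may disproportionate faster than it reduces the ring alkene, both faces of which carry a neighbouring substituent. Long exposure could also allow 1,4-elimination of silanol to a naphthalene. The fallback sets out from 15 and replaces the concerted transfer by surface-catalysed hydrogenation: H2 (1 atm) over 5% Pt/C in EtOAc at rt. Platinum is chosen because it migrates double bonds and cleaves benzylic C–O bonds far less than palladium. It comes back at 16 and makes no compound outside the list (F0).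

**Further compounds**
F1 | step 9 | (E)-4-(8-methoxy-1-{[2-(trimethylsilyl)ethoxy]methoxy}naphthalen-2-yl)but-3-en-2-one | CC(=O)/C=C/c1ccc2cccc(OC)c2c1OCOCC[Si](C)(C)C
F2 | step 9 | (S,E)-4-(8-methoxy-1-{[2-(trimethylsilyl)ethoxy]methoxy}naphthalen-2-yl)but-3-en-2-ol | C[C@H](O)/C=C/c1ccc2cccc(OC)c2c1OCOCC[Si](C)(C)C
F3 | step 9 | (S,E)-4-(8-methoxy-1-{[2-(trimethylsilyl)ethoxy]methoxy}naphthalen-2-yl)but-3-en-2-yl pyridine-2-carboxylate | C[C@H](OC(=O)c1ccccn1)/C=C/c1ccc2cccc(OC)c2c1OCOCC[Si](C)(C)C
F4 | step 9 | {2-[(S)-1-(tert-butyldimethylsilyloxy)prop-2-en-1-yl]-6-methoxyphenyl}magnesium bromide | COc1cccc([C@@H](O[Si](C)(C)C(C)(C)C)C=C)c1[Mg]Br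
F5 | step 9 | tert-butyl{[(S)-1-(3-methoxy-2-{(R,E)-1-(8-methoxy-1-{[2-(trimethylsilyl)ethoxy]methoxy}naphthalen-2-yl)but-2-en-1-yl}phenyl)prop-2-en-1-yl]oxy}dimethylsilane | COc1cccc([C@@H](O[Si](C)(C)C(C)(C)C)C=C)c1[C@H](/C=C/C)c1ccc2cccc(OC)c2c1OCOCC[Si](C)(C)C
F6 | step 1 | racemic 1-(2-bromo-3-methoxyphenyl)prop-2-en-1-ol | COc1cccc(C(O)C=C)c1Br
F7 | step 1 | (S)-(2-bromo-3-methoxyphenyl)[(R)-oxiran-2-yl]methanol | COc1cccc([C@H](O)[C@H]2CO2)c1Br
F0 | step 11 | none | none
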